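**Retrosynthetic overview**
1. Locants: the flavone part has benzo ring A, pyranone ring C (O1, C2, C3, C4) and aryl ring B (C1' to C6'). The isoflavone part has benzo ring D (C5'' to C8''), pyranone ring E and aryl ring F. The two parts meet at C3'–C8''.
2. Last disconnection: the six phenols are carried as methyl ethers and freed together at the end.
3. Key disconnection: C2–C1' and O1–C2 in one operation. The enabling feature is that C2 of ring C carries O1 and lies β to the C4 carbonyl, so ring C is the internal Michael adduct of the ring A phenol O1 to an ynone C4(=O)–C3≡C2. Opening O1–C2 leaves C2 as the sp C–H end of an ethynyl ketone of the same oxidation level, ready for Sonogashira coupling with an iodide at C1'.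
4. Iodide half: C3'–C8'' by halogen-selective Suzuki coupling of 8-iodo-tri-O-methylgenistein with (5-bromo-2-methoxyphenyl)boronic acid, then Br to I exchange at C1'. Ethynyl ketone half: 2-hydroxy-4,6-dimethoxybenzaldehyde by O-silylation, ethynyl Grignard addition and oxidation.
5. Ring order: D, E and F come with genistein, B is attached, A arrives with the ethynyl ketone, and C is formed last, in the key step.

Key step: step 8

Assumption: the target SMILES carries no stereodescriptor, so the C3'–C8'' axis (three small ortho oxygen substituents) is treated as configurationally labile and no axial control is planned.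

Step 1
Reactants: 1 genistein
Product: 2 5,7-dimethoxy-3-(4-methoxyphenyl)-4H-chromen-4-one (tri-O-methylgenistein)
Conditions: Me2SO4 (excess), K2CO3, acetone, reflux
Reagents that add atoms: dimethyl sulfate, COS(=O)(=O)OC
Why: Williamson-type O-methylation of the three phenoxides; excess reagent at reflux should also alkylate the hydrogen-bonded 5''-OH, and the hard electrophile favours O- over C-alkylation.

Step 2
Reactants: 2 tri-O-methylgenistein
Product: 3 8-iodo-5,7-dimethoxy-3-(4-methoxyphenyl)-4H-chromen-4-one
Conditions: N-iodosuccinimide, CF3CO2H (cat.), MeCN, 0 °C to rt, dark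
Reagents that add atoms: N-iodosuccinimide, O=C1CCC(=O)N1I
Why: Electrophilic aromatic iodination with acid-activated N-iodosuccinimide should occur on ring D, the most electron-rich ring, at C8'', which lies between 7''-OMe and the ring oxygen and is less crowded than C6'' between two methoxy groups, as is usual for 5,7-dimethoxy(iso)flavones.

Step 3
Reactants: 3 8-iodo-tri-O-methylgenistein; 4 (5-bromo-2-methoxyphenyl)boronic acid
Product: 5 8-(5-bromo-2-methoxyphenyl)-5,7-dimethoxy-3-(4-methoxyphenyl)-4H-chromen-4-one
Conditions: Pd(PPh3)4 (cat.), Na2CO3, DME/H2O, 80 °C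
Reagents that add atoms: none
Why: Suzuki–Miyaura coupling in which zerovalent palladium bearing PPh3 inserts into the C–I bond of 3 far faster than into the C–Br bond of the electron-rich anisyl unit, so the bromide should survive as the handle at C1'.

Step 4
Reactants: 5 aryl bromide
Product: 6 8-(5-iodo-2-methoxyphenyl)-5,7-dimethoxy-3-(4-methoxyphenyl)-4H-chromen-4-one
Conditions: CuI (cat.), trans-N,N'-dimethylcyclohexane-1,2-diamine (cat.), NaI (excess), 1,4-dioxane, 110 °C
Reagents that add atoms: sodium iodide, [Na+].[I-]
Why: Copper-catalysed aromatic Finkelstein halogen exchange, driven by precipitation of NaBr from dioxane, should turn the sluggish electron-rich bromide into an iodide that couples at room temperature; the ethers and the pyranone are inert to it.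

Step 5
Reactants: 7 2-hydroxy-4,6-dimethoxybenzaldehyde
Product: 8 2,4-dimethoxy-6-[(triisopropylsilyl)oxy]benzaldehyde
Conditions: i-Pr3SiCl, imidazole, DMF, rt
Reagents that add atoms: triisopropylsilyl chloride, CC(C)[Si](Cl)(C(C)C)C(C)C
Why: Silyl ether formation at the phenol; the bulky TIPS group is chosen because it resists O-to-O migration in step 6 and leaves cleanly with fluoride in step 8.

Step 6
Reactants: 8 silyloxy aldehyde
Product: 9 rac-1-{2,4-dimethoxy-6-[(triisopropylsilyl)oxy]phenyl}prop-2-yn-1-ol
Conditions: HC≡CMgBr, THF, −78 to 0 °C; aq. NH4Cl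
Reagents that add atoms: ethynylmagnesium bromide, C#C[Mg]Br
Why: Grignard 1,2-addition of the acetylide to the aldehyde; the carbinol centre forms as a racemate without control, which does not matter because step 7 removes it.

Step 7
Reactants: 9 propargylic alcohol
Product: 10 1-{2,4-dimethoxy-6-[(triisopropylsilyl)oxy]phenyl}prop-2-yn-1-one
Conditions: MnO2 (excess), CH2Cl2, rt
Reagents that add atoms: none
Why: MnO2 oxidation of a benzylic and propargylic alcohol under neutral conditions should give the ethynyl ketone without touching the silyl ether or the terminal alkyne.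

Step 8
Reactants: 6 aryl iodide; 10 ethynyl ketone
Product: 13 8-[5-(5,7-dimethoxy-4-oxo-4H-chromen-2-yl)-2-methoxyphenyl]-5,7-dimethoxy-3-(4-methoxyphenyl)-4H-chromen-4-one (hexa-O-methyl ether of the target), via silyl ynone 11 (not isolated), via phenol ynone 12 (not isolated)
Conditions: Pd(PPh3)2Cl2 (cat.), CuI (cat.), i-Pr2NEt, degassed THF, rt, slow addition of 10; then Bu4NF, 4-(dimethylamino)pyridine (DMAP, cat.), 0 °C to rt, same flask
Reagents that add atoms: none
Why: Zerovalent palladium inserts into the only C–I bond (C1' of ring B), the copper acetylide of the acidic ethynyl ketone C–H transmetalates and reductive elimination forms C2–C1', a Sonogashira coupling of the kind known for aryl ethynyl ketones and aryl iodides. Fluoride then frees O1, and the ring A phenoxide adds to C2, the Michael terminus of the C4(=O)–C3≡C2 ynone, after which the allenolate is protonated at C3 by the ammonium iodide left from the first stage. Ring C is closed in the 6-endo-dig mode, the known base- or DMAP-mediated cyclisation of o-alkynoylphenols to flavones, and since the ynone already has the flavone oxidation level no oxidant is needed. No stereocentre is created. Two selectivities are needed: O1 must stay silent until the C–C bond exists, which the TIPS ether secures because a free phenol would close early to a 2-unsubstituted chromone that cannot couple, and closure must go to C2 and not 5-exo to C3 (aurone), which the polarisation of the ynone, the aprotic medium and the reversible conjugate addition of DMAP at C2 secure. The isoflavone rings D to F, the methyl ethers and the hindered C3'–C8'' biaryl are spectators under these mild conditions.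

Step 9
Reactants: 13 hexa-O-methyl ether
Product: 14 8-[5-(5,7-dihydroxy-4-oxo-4H-chromen-2-yl)-2-hydroxyphenyl]-5,7-dihydroxy-3-(4-hydroxyphenyl)-4H-chromen-4-one (target)
Conditions: BBr3 (excess), CH2Cl2, −78 °C to rt; then H2O
Reagents that add atoms: none
Why: Lewis-acid aryl methyl ether cleavage with BBr3 (boron complexation, bromide attack on methyl) should remove all six methyl groups, and working at or below room temperature instead of in hot mineral acid avoids opening and re-closure of ring E (Wessely–Moser rearrangement), which would move ring B from C8'' to C6''.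

**Compound list**
1 | genistein | O=c1c(-c2ccc(O)cc2)coc2cc(O)cc(O)c12 | starting material
2 | 5,7-dimethoxy-3-(4-methoxyphenyl)-4H-chromen-4-one | COc1ccc(cc1)-c2coc3cc(OC)cc(OC)c3c2=O | intermediate
3 | 8-iodo-5,7-dimethoxy-3-(4-methoxyphenyl)-4H-chromen-4-one | COc1ccc(cc1)-c2coc3c(I)c(OC)cc(OC)c3c2=O | intermediate
4 | (5-bromo-2-methoxyphenyl)boronic acid | COc1ccc(Br)cc1B(O)O | starting material
5 | 8-(5-bromo-2-methoxyphenyl)-5,7-dimethoxy-3-(4-methoxyphenyl)-4H-chromen-4-one | COc1ccc(cc1)-c2coc3c(-c4cc(Br)ccc4OC)c(OC)cc(OC)c3c2=O | intermediate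
6 | 8-(5-iodo-2-methoxyphenyl)-5,7-dimethoxy-3-(4-methoxyphenyl)-4H-chromen-4-one | COc1ccc(cc1)-c2coc3c(-c4cc(I)ccc4OC)c(OC)cc(OC)c3c2=O | intermediate
7 | 2-hydroxy-4,6-dimethoxybenzaldehyde | COc1cc(O)c(C=O)c(OC)c1 | starting material
8 | 2,4-dimethoxy-6-[(triisopropylsilyl)oxy]benzaldehyde | COc1cc(O[Si](C(C)C)(C(C)C)C(C)C)c(C=O)c(OC)c1 | intermediate
9 | rac-1-{2,4-dimethoxy-6-[(triisopropylsilyl)oxy]phenyl}prop-2-yn-1-ol (racemate) | COc1cc(O[Si](C(C)C)(C(C)C)C(C)C)c(C(O)C#C)c(OC)c1 | intermediate
10 | 1-{2,4-dimethoxy-6-[(triisopropylsilyl)oxy]phenyl}prop-2-yn-1-one | COc1cc(O[Si](C(C)C)(C(C)C)C(C)C)c(C(=O)C#C)c(OC)c1 | intermediate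
11 | silyl ynone: 8-[5-(3-{2,4-dimethoxy-6-[(triisopropylsilyl)oxy]phenyl}-3-oxoprop-1-yn-1-yl)-2-methoxyphenyl]-5,7-dimethoxy-3-(4-methoxyphenyl)-4H-chromen-4-one | COc1ccc(cc1)-c2coc3c(-c4cc(C#CC(=O)c5c(OC)cc(OC)cc5O[Si](C(C)C)(C(C)C)C(C)C)ccc4OC)c(OC)cc(OC)c3c2=O | intermediate
12 | phenol ynone: 8-{5-[3-(2-hydroxy-4,6-dimethoxyphenyl)-3-oxoprop-1-yn-1-yl]-2-methoxyphenyl}-5,7-dimethoxy-3-(4-methoxyphenyl)-4H-chromen-4-one | COc1ccc(cc1)-c2coc3c(-c4cc(C#CC(=O)c5c(OC)cc(OC)cc5O)ccc4OC)c(OC)cc(OC)c3c2=O | intermediate
13 | 8-[5-(5,7-dimethoxy-4-oxo-4H-chromen-2-yl)-2-methoxyphenyl]-5,7-dimethoxy-3-(4-methoxyphenyl)-4H-chromen-4-one | COc1ccc(cc1)-c2coc3c(-c4cc(ccc4OC)-c5cc(=O)c6c(OC)cc(OC)cc6o5)c(OC)cc(OC)c3c2=O | intermediate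
14 | 8-[5-(5,7-dihydroxy-4-oxo-4H-chromen-2-yl)-2-hydroxyphenyl]-5,7-dihydroxy-3-(4-hydroxyphenyl)-4H-chromen-4-one | O=c1cc(-c2ccc(O)c(-c3c(O)cc(O)c4c(=O)c(-c5ccc(O)cc5)coc34)c2)oc2cc(O)cc(O)c12 | target

**Step count**
Total step count: 9. Longest linear sequence: 6 steps (steps 1, 2, 3, 4, 8, 9); the side branch is steps 5 to 7.

**Steps most likely to fail**

First, step 8. The electron-poor terminal alkyne may oligomerise under the amine base or dimerise oxidatively before it transmetalates, or the freed phenoxide may close at C3 instead of C2. The fallback sets out from 6 and 9 and comes back at 13. It makes the same C2–C1' bond at the alcohol oxidation level, so no Michael acceptor is present during the coupling.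
- Sonogashira coupling of the robust propargylic alcohol 9 with 6 (Pd(PPh3)2Cl2, CuI, Et3N, THF, 40 °C) should give the diaryl propargylic alcohol F1.
- MnO2 in CH2Cl2 should oxidise it to the silyl ynone 11, now isolated and purified free of copper.
- Bu4NF with catalytic DMAP in THF should then close ring C to 13.

Second, step 3. Palladium may also insert into the C–Br bond of 4 or of product 5, which leads to oligomerisation, and the boronic acid may protodeboronate while transmetalation at the hindered C8'' is slow. The fallback sets out from 3 and comes back at 5, with the polarity of the coupling reversed.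
- Miyaura borylation of 3 (B2pin2, Pd(dppf)Cl2 with dppf = 1,1'-bis(diphenylphosphino)ferrocene, KOAc, dioxane, 90 °C) should give the isoflavone 8-pinacolboronate F2.
- Suzuki coupling of F2 with commercial 4-bromo-2-iodoanisole (COc1ccc(Br)cc1I; Pd(PPh3)4, Na2CO3, DME/H2O) should give 5. The boron partner now carries no halogen, and iodide competes with bromide within one electrophile.

Third, step 2. The iodinating agent may attack C6'' or add twice. The fallback sets out from 2 and comes back at 3. It fixes the iodine next to a free phenol before ring E exists.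
- Alkaline ring opening of 2 (NaOH, aqueous EtOH, reflux) removes C2'' as formate and should give the 2-hydroxydeoxybenzoin F3.
- Iodination ortho to the free hydroxyl (I2, HIO3, aqueous EtOH) should give the 3-iodo deoxybenzoin F4.
- N,N-Dimethylformamide dimethyl acetal (toluene, 100 °C, then dilute acid) returns the one-carbon unit and re-closes ring E through that hydroxyl. The iodine then sits at C8'' in 3.

**Further compounds**
F1 | step 8 | rac-8-[5-(3-{2,4-dimethoxy-6-[(triisopropylsilyl)oxy]phenyl}-3-hydroxyprop-1-yn-1-yl)-2-methoxyphenyl]-5,7-dimethoxy-3-(4-methoxyphenyl)-4H-chromen-4-one | COc1ccc(cc1)-c2coc3c(-c4cc(C#CC(O)c5c(OC)cc(OC)cc5O[Si](C(C)C)(C(C)C)C(C)C)ccc4OC)c(OC)cc(OC)c3c2=O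
F2 | step 3 | 5,7-dimethoxy-3-(4-methoxyphenyl)-8-(4,4,5,5-tetramethyl-1,3,2-dioxaborolan-2-yl)-4H-chromen-4-one | COc1ccc(cc1)-c2coc3c(B4OC(C)(C)C(C)(C)O4)c(OC)cc(OC)c3c2=O
F3 | step 2 | 1-(2-hydroxy-4,6-dimethoxyphenyl)-2-(4-methoxyphenyl)ethan-1-one | COc1ccc(CC(=O)c2c(O)cc(OC)cc2OC)cc1
F4 | step 2 | 1-(2-hydroxy-3-iodo-4,6-dimethoxyphenyl)-2-(4-methoxyphenyl)ethan-1-one | COc1ccc(CC(=O)c2c(O)c(I)c(OC)cc2OC)cc1
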